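You read the flask at 2.5 h, and you want to know how far substrate and partner have gone by then. In the earlier runs the bis adduct readings lie between 0% and 2%, so I count substrate and partner as consumed one for one.

the same everywhere: substrate 0.20 M
- spring: partner 0.27 M; scavenger 0.060 M; run made earlier
- winter: partner 0.42 M; scavenger 0.060 M; run made earlier
- flask: partner 0.190 M; scavenger 0.0600 M; time 2.5 h

- spring (time / h: substrate / %, bis adduct / %): 0.200: 84, 2; 0.500: 71, 0; 1.00: 57, 0; 2.50: 30, 0
- winter (time / h: substrate / %, bis adduct / %): 0.200: 79, 2; 0.500: 63, 1; 1.00: 39, 1; 2.50: 17, 1

(each reading ± 1.5 percentage points)

- part of the substrate that has reacted at 2.5 h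
- share of the unused partner that is free and not bound as idle adduct, at 2.5 h

Take the rate as k[substrate][partner], with charges cA and cB, and integrate it in closed form. Let a and b be the fractions of substrate and partner left at time t:

k = ln(b/a) / ((cB − cA) t)

The last readings give 2.70 /M/h for spring and 2.31 /M/h for winter, with mean 2.51 /M/h. Now fold the flask into one number, the reading time measured in units of the reaction's own time at the mean charge:

N = k√(cA·cB)·t = 1.22

For charges this close,

c = N/(N+1) · √(cB/cA) = 53.6%

Was one number enough? Using spring's k or winter's k instead moves c between 55.4% and 51.6%. N has no term for binding, so I give no figure for fr.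

The forecast said 54% and 72%, adding of the second that “the runs barely constrain it”. The flask gives 53.4% and 84.3%.

    substrate + partner → single product + released group (k = 0.0450 /M/min)
    scavenger + released group → scavenged by-product (k = 5.90 /M/min)
    partner + released group ⇌ idle adduct, settled at all times (K = 5.30 /M)
    partner + single product → bis adduct + released group (k = 0.00130 /M/min)

This flask has not come to rest at 2.5 h: 46.6% of the substrate and 36.3% of the partner are still there unbound, beside 0.0353 M of released group, with scavenger at 0%. Over 25.0 h, N grows to 12.2, which gives 90.1%. The computed flask reaches 86.2%, less than that, with bis adduct up from 0.658% to 3.17%.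

For a flask charged with 0.12 M of substrate, other charges held, N = 0.946 gives 61.2%, a rough figure, since that flask has 1.58 equiv of partner and the short form was made for nearly equal charges. The computed result is 61.3%.

The numbers in the tables were generated by integration from invented constants; the scatter is artificial.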